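**Retrosynthetic overview**
1. Last disconnections: the C3–O ester bond (to (2E,4E)-octa-2,4-dienoic acid) and the N-Boc and O-silyl groups.
2. Key disconnection: C4a–C5 and C7–C8 of the carbocycle, made in one flask by a formal [3+3] annulation of a piperidine enecarbamate (C8–C8a–C4a as 1,3-dinucleophile) with an (E)-enal (C5–C6–C7, side chain on C5); C8a–H then enters as hydride.
3. Enabling feature: C8a, the ring-fusion carbon bonded to N, lies between C8 (CH2) and C4a (CH). Written as a 6-methyl-3,4-dihydro-2H-pyridine N-carbamate, the piperidine ring (N1, C2, C3, C4, C4a, C8a) holds an enamide whose β-carbon (C4a) and allylic methyl (C8) are nucleophilic in turn, and the carbamate holds the C2 methyl axial so that it steers C4a and C8a.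
4. Ring order: piperidine ring first (cyclodehydration of an acyclic δ-carbamoyl ketone; C2 and C3 from asymmetric aminohydroxylation of ethyl crotonate), carbocycle second (key step).
5. Enal: C5' carbinol from (R)-2-propyloxirane, enal function by cross-metathesis.

Key step: step 9

Remark on the chemistry: the core is numbered as in quinoline (N1, C2 … C8a) and the octyl chain with primed numbers; the target SMILES is read as (2R,3R,4aS,5S,8aR,5'R), with cis ring fusion, H4a/H5/H8a all cis, and the C2 methyl and C3 oxygen cis to each other and on the face of H4a and H8a.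

**Step 1**
Reactants: 1 ethyl (E)-but-2-enoate
Product: 2 ethyl (2S,3R)-3-{[(benzyloxy)carbonyl]amino}-2-hydroxybutanoate
Conditions: BnOC(O)NH2, t-BuOCl, NaOH, K2OsO2(OH)4 (4 mol%), hydroquinidine 1,4-phthalazinediyl diether (DHQD)2PHAL (5 mol%), n-PrOH/H2O 1:1, 0 °C → rt
Reagents that add atoms: benzyl carbamate NC(=O)OCc1ccccc1; water O
Why: Sharpless asymmetric aminohydroxylation (carbamate variant) of a crotonate; syn addition to the E-alkene gives the syn amino alcohol, the phthalazine ligand places N on C3, and the (DHQD) ligand selects the face that gives (2S,3R), the later C3 and C2 of the target.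

**Step 2**
Reactants: 2 ethyl (2S,3R)-3-{[(benzyloxy)carbonyl]amino}-2-hydroxybutanoate
Product: 3 ethyl (2S,3R)-2-(benzyloxy)-3-{[(benzyloxy)carbonyl]amino}butanoate
Conditions: BnOC(=NH)CCl3, TfOH (5 mol%), CH2Cl2/cyclohexane 1:2, 0 °C → rt
Reagents that add atoms: benzyl 2,2,2-trichloroacetimidate ClC(Cl)(Cl)C(=N)OCc1ccccc1
Why: acid-catalysed O-benzylation with the trichloroacetimidate; no base is present, so the α-stereocentre should not epimerise and the carbamate should not close to an oxazolidinone.

**Step 3**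
Reactants: 3 ethyl (2S,3R)-2-(benzyloxy)-3-{[(benzyloxy)carbonyl]amino}butanoate
Product: 5 benzyl N-[(2R,3R,4E)-3-(benzyloxy)-6-oxohept-4-en-2-yl]carbamate, via aldehyde 4 (not isolated)
Conditions: i-Bu2AlH (2.2 equiv), CH2Cl2, −78 °C; then Ph3P=CHC(O)CH3, −78 °C → rt
Reagents that add atoms: 1-(triphenyl-λ5-phosphanylidene)propan-2-one CC(=O)C=P(c1ccccc1)(c1ccccc1)c1ccccc1
Why: half-reduction of the α-alkoxy ester with i-Bu2AlH followed by Wittig olefination in the same flask; the stabilised ylide should give the E-enone and the epimerisable α-alkoxy aldehyde is not isolated.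

**Step 4**
Reactants: 5 benzyl N-[(2R,3R,4E)-3-(benzyloxy)-6-oxohept-4-en-2-yl]carbamate
Product: 6 benzyl N-[(2R,3R)-3-(benzyloxy)-6-oxoheptan-2-yl]carbamate
Conditions: H2 (1 atm), RhCl(PPh3)3 (5 mol%), benzene/EtOH 1:1, rt
Reagents that add atoms: none
Why: homogeneous hydrogenation with RhCl(PPh3)3 saturates the disubstituted C=C bond and leaves the benzyl ether, the benzyl carbamate and the ketone untouched.

**Step 5**
Reactants: 6 benzyl N-[(2R,3R)-3-(benzyloxy)-6-oxoheptan-2-yl]carbamate
Product: 7 benzyl (2R,3R)-3-(benzyloxy)-2,6-dimethyl-3,4-dihydropyridine-1(2H)-carboxylate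
Conditions: TsOH·H2O (5 mol%), toluene, reflux, Dean–Stark trap
Reagents that add atoms: none
Why: acid-catalysed cyclodehydration of a δ-carbamoyl ketone; the carbamate N adds to the ketone and the N-acyliminium ion loses a ring proton to give the endocyclic, trisubstituted enecarbamate, which closes the piperidine ring (N1–C8a bond).

**Step 6**
Reactants: 8 (2R)-2-propyloxirane; 9 5-bromopent-1-ene
Product: 11 (4R)-dec-9-en-4-ol, via pent-4-en-1-ylmagnesium bromide 10 (not isolated)
Conditions: 9, Mg, THF, rt; then 8, CuI (10 mol%), THF, −30 → 0 °C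
Reagents that add atoms: none
Why: copper-catalysed opening of a terminal epoxide by a Grignard reagent at the CH2 terminus; the stereocentre is not touched, so the (R)-epoxide gives the (R)-carbinol (later C5').

**Step 7**
Reactants: 11 (4R)-dec-9-en-4-ol
Product: 12 tert-butyl{[(4R)-dec-9-en-4-yl]oxy}dimethylsilane
Conditions: TBSCl, imidazole, DMF, rt
Reagents that add atoms: tert-butyl(chloro)dimethylsilane CC(C)(C)[Si](C)(C)Cl
Why: standard silylation of a secondary alcohol; the TBS ether should survive every step up to the final acid treatment.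

**Step 8**
Reactants: 12 tert-butyl{[(4R)-dec-9-en-4-yl]oxy}dimethylsilane
Product: 13 (2E,8R)-8-{[tert-butyl(dimethyl)silyl]oxy}undec-2-enal
Conditions: (E)-but-2-enal (4 equiv), RuCl2(H2IMes)(=CH-C6H4-2-O-i-Pr) (second-generation Hoveyda–Grubbs catalyst, H2IMes = 1,3-dimesitylimidazolidin-2-ylidene; 3 mol%), CH2Cl2, 40 °C
Reagents that add atoms: (E)-but-2-enal C/C=C/C=O
Why: olefin cross-metathesis of a terminal alkene with crotonaldehyde; the conjugated product should form as the E-enal while propene leaves.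

**Step 9**
Reactants: 7 benzyl (2R,3R)-3-(benzyloxy)-2,6-dimethyl-3,4-dihydropyridine-1(2H)-carboxylate; 13 (2E,8R)-8-{[tert-butyl(dimethyl)silyl]oxy}undec-2-enal
Product: 16 benzyl (2R,3R,4aS,5S,8aR)-3-(benzyloxy)-5-[(5R)-5-{[tert-butyl(dimethyl)silyl]oxy}octyl]-2-methyl-3,4,4a,5,6,8a-hexahydroquinoline-1(2H)-carboxylate, via exocyclic enecarbamate aldehyde 14 (not isolated), via dienyl carbamate 15 (not isolated)
Conditions: (2R,5R)-5-benzyl-2-tert-butyl-3-methylimidazolidin-4-one·CF3CO2H (20 mol%), CH2Cl2/i-PrOH 85:15, −20 °C → rt; then Et3SiH, CF3CO2H, CH2Cl2, −40 → 0 °C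
Reagents that add atoms: none
Why: Proposed new method: the imidazolidinone converts 13 into its (E)-iminium ion, the enamide β-carbon C4a of 7 adds to the β-carbon C5, the resulting N-acyliminium ion loses a C8 proton to give exocyclic enecarbamate 14, whose C8 adds to the re-formed iminium carbon C7, and loss of the amine and of a C6 proton gives dienyl carbamate 15; Et3SiH/CF3CO2H then reduces 15 at C8a through the conjugated N-acyliminium ion. The closest known reactions are the Stork α,α'-annulation of ketone enamines with enals (a carbo-[3+3] of the same polarity), iminium-catalysed Friedel–Crafts and Mukaiyama–Michael additions of weak π-nucleophiles to enals, the formal aza-[3+3] of secondary enamides with enals, and the trans-selective acid/hydride reduction of 2,6-disubstituted enecarbamates; the use of a tertiary enecarbamate as a C,C-1,3-dinucleophile toward an iminium ion is the untested element. The carbocycle (C4a, C5, C6, C7, C8, C8a) closes in the second bond formation as a 6-(enolendo)-exo-trig Mannich-type cyclisation. C5 is set by the catalyst, whose benzyl group shields one face of the iminium ion so that the (2R,5R) enantiomer should give 5S; C4a is set by the piperidine ring, because A(1,3) strain with the Cbz group holds the C2 methyl axial and the electrophile enters axially on the opposite face; C8a is set in the reduction, where hydride enters axially on the face of the axial methyl and anti to the axial C4a–C5 bond, which gives the cis ring fusion and the trans relation of C2–CH3 and C8a–C8. The step needs C4a to react before C8 and 1,4- instead of 1,2-addition to the enal: the first is secured by the endocyclic position of the enamide double bond in 7, the second by iminium activation. Epimerisation at C4a through the tetrasubstituted enecarbamate is held back because H4a lies near the plane of the N-acyliminium ion, and 15 is therefore reduced without isolation.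

**Step 10**
Reactants: 16 benzyl (2R,3R,4aS,5S,8aR)-3-(benzyloxy)-5-[(5R)-5-{[tert-butyl(dimethyl)silyl]oxy}octyl]-2-methyl-3,4,4a,5,6,8a-hexahydroquinoline-1(2H)-carboxylate
Product: 18 tert-butyl (2R,3R,4aS,5S,8aR)-5-[(5R)-5-{[tert-butyl(dimethyl)silyl]oxy}octyl]-3-hydroxy-2-methyloctahydroquinoline-1(2H)-carboxylate, via amino alcohol 17 (not isolated)
Conditions: H2 (1 atm), Pd(OH)2/C, EtOAc, rt; filtration; then Boc2O, 40 °C
Reagents that add atoms: di-tert-butyl dicarbonate CC(C)(C)OC(=O)OC(=O)OC(C)(C)C
Why: one catalytic hydrogenation saturates the ring alkene (a C6=C7 positional isomer from step 9 would converge here to the same compound) and cleaves the benzyl ether and the benzyl carbamate by hydrogenolysis; Boc2O then acylates the secondary amine in preference to the secondary alcohol, and no stereocentre is formed or touched.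

**Step 11**
Reactants: 19 (E)-hex-2-enal
Product: 20 (2E,4E)-octa-2,4-dienoic acid
Conditions: CH2(CO2H)2, pyridine, piperidine (cat.), 90 °C
Reagents that add atoms: malonic acid OC(=O)CC(=O)O
Why: Doebner modification of the Knoevenagel condensation; decarboxylative elimination should give the 2E acid and the E geometry of the enal is carried over to C4=C5.

**Step 12**
Reactants: 20 (2E,4E)-octa-2,4-dienoic acid; 18 tert-butyl (2R,3R,4aS,5S,8aR)-5-[(5R)-5-{[tert-butyl(dimethyl)silyl]oxy}octyl]-3-hydroxy-2-methyloctahydroquinoline-1(2H)-carboxylate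
Product: 22 tert-butyl (2R,3R,4aS,5S,8aR)-5-[(5R)-5-{[tert-butyl(dimethyl)silyl]oxy}octyl]-2-methyl-3-{[(2E,4E)-octa-2,4-dienoyl]oxy}octahydroquinoline-1(2H)-carboxylate, via mixed anhydride 21 (not isolated)
Conditions: 20, 2,4,6-Cl3C6H2COCl, Et3N, THF, rt; then 18, 4-(dimethylamino)pyridine, toluene, rt → 50 °C
Reagents that add atoms: none
Why: Yamaguchi esterification; 4-(dimethylamino)pyridine attacks the mixed anhydride at the dienoyl carbonyl and the acylpyridinium ion acylates the C3 hydroxyl, the only free nucleophile since N carries Boc and C5'–O carries TBS; the C3 configuration is retained.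

**Step 13**
Reactants: 22 tert-butyl (2R,3R,4aS,5S,8aR)-5-[(5R)-5-{[tert-butyl(dimethyl)silyl]oxy}octyl]-2-methyl-3-{[(2E,4E)-octa-2,4-dienoyl]oxy}octahydroquinoline-1(2H)-carboxylate
Product: 23 (2R,3R,4aS,5S,8aR)-5-[(5R)-5-hydroxyoctyl]-2-methyldecahydroquinolin-3-yl (2E,4E)-octa-2,4-dienoate (CNP0186076.5)
Conditions: CF3CO2H/CH2Cl2/H2O 10:10:1, 0 °C → rt; aq. NaHCO3
Reagents that add atoms: none
Why: acidolysis removes the Boc group (tert-butyl cation, then decarboxylation) and hydrolyses the TBS ether in the same operation; the dienoate ester and all stereocentres should be unaffected by acid.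

**Compound list**
1 | ethyl (E)-but-2-enoate | CCOC(=O)/C=C/C | starting material
2 | ethyl (2S,3R)-3-{[(benzyloxy)carbonyl]amino}-2-hydroxybutanoate | C[C@@H](NC(=O)OCc1ccccc1)[C@H](O)C(=O)OCC | intermediate
3 | ethyl (2S,3R)-2-(benzyloxy)-3-{[(benzyloxy)carbonyl]amino}butanoate | C[C@@H](NC(=O)OCc1ccccc1)[C@H](OCc1ccccc1)C(=O)OCC | intermediate
4 | benzyl N-[(2R,3S)-3-(benzyloxy)-4-oxobutan-2-yl]carbamate | C[C@@H](NC(=O)OCc1ccccc1)[C@H](OCc1ccccc1)C=O | intermediate (not isolated)
5 | benzyl N-[(2R,3R,4E)-3-(benzyloxy)-6-oxohept-4-en-2-yl]carbamate | C[C@@H](NC(=O)OCc1ccccc1)[C@H](OCc1ccccc1)/C=C/C(C)=O | intermediate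
6 | benzyl N-[(2R,3R)-3-(benzyloxy)-6-oxoheptan-2-yl]carbamate | C[C@@H](NC(=O)OCc1ccccc1)[C@H](OCc1ccccc1)CCC(C)=O | intermediate
7 | benzyl (2R,3R)-3-(benzyloxy)-2,6-dimethyl-3,4-dihydropyridine-1(2H)-carboxylate | C[C@@H]1[C@H](OCc2ccccc2)CC=C(C)N1C(=O)OCc1ccccc1 | intermediate
8 | (2R)-2-propyloxirane | CCC[C@@H]1CO1 | starting material
9 | 5-bromopent-1-ene | BrCCCC=C | starting material
10 | pent-4-en-1-ylmagnesium bromide | C=CCCC[Mg]Br | intermediate (not isolated)
11 | (4R)-dec-9-en-4-ol | CCC[C@@H](O)CCCCC=C | intermediate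
12 | tert-butyl{[(4R)-dec-9-en-4-yl]oxy}dimethylsilane | CCC[C@@H](O[Si](C)(C)C(C)(C)C)CCCCC=C | intermediate
13 | (2E,8R)-8-{[tert-butyl(dimethyl)silyl]oxy}undec-2-enal | CCC[C@@H](O[Si](C)(C)C(C)(C)C)CCCC/C=C/C=O | intermediate
14 | benzyl (2R,3R,5S)-3-(benzyloxy)-5-[(3S,8R)-8-{[tert-butyl(dimethyl)silyl]oxy}-1-oxoundecan-3-yl]-2-methyl-6-methylidenepiperidine-1-carboxylate | O(Cc1ccccc1)[C@@H]1C[C@@H]([C@@H](CCCC[C@H](O[Si](C)(C)C(C)(C)C)CCC)CC=O)C(=C)N(C(=O)OCc2ccccc2)[C@@H]1C | intermediate (not isolated)
15 | benzyl (2R,3R,4aS,5S)-3-(benzyloxy)-5-[(5R)-5-{[tert-butyl(dimethyl)silyl]oxy}octyl]-2-methyl-3,4,4a,5-tetrahydroquinoline-1(2H)-carboxylate | O(Cc1ccccc1)[C@@H]1C[C@H]2[C@@H](CCCC[C@H](O[Si](C)(C)C(C)(C)C)CCC)C=CC=C2N(C(=O)OCc3ccccc3)[C@@H]1C | intermediate (not isolated)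
16 | benzyl (2R,3R,4aS,5S,8aR)-3-(benzyloxy)-5-[(5R)-5-{[tert-butyl(dimethyl)silyl]oxy}octyl]-2-methyl-3,4,4a,5,6,8a-hexahydroquinoline-1(2H)-carboxylate | O(Cc1ccccc1)[C@@H]1C[C@H]2[C@@H](CCCC[C@H](O[Si](C)(C)C(C)(C)C)CCC)CC=C[C@H]2N(C(=O)OCc3ccccc3)[C@@H]1C | intermediate
17 | (2R,3R,4aS,5S,8aR)-5-[(5R)-5-{[tert-butyl(dimethyl)silyl]oxy}octyl]-2-methyldecahydroquinolin-3-ol | O[C@@H]1C[C@H]2[C@@H](CCCC[C@H](O[Si](C)(C)C(C)(C)C)CCC)CCC[C@H]2N[C@@H]1C | intermediate (not isolated)
18 | tert-butyl (2R,3R,4aS,5S,8aR)-5-[(5R)-5-{[tert-butyl(dimethyl)silyl]oxy}octyl]-3-hydroxy-2-methyloctahydroquinoline-1(2H)-carboxylate | O[C@@H]1C[C@H]2[C@@H](CCCC[C@H](O[Si](C)(C)C(C)(C)C)CCC)CCC[C@H]2N(C(=O)OC(C)(C)C)[C@@H]1C | intermediate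
19 | (E)-hex-2-enal | CCC/C=C/C=O | starting material
20 | (2E,4E)-octa-2,4-dienoic acid | CCC/C=C/C=C/C(=O)O | intermediate
21 | (2E,4E)-octa-2,4-dienoic 2,4,6-trichlorobenzoic anhydride | CCC/C=C/C=C/C(=O)OC(=O)c1c(Cl)cc(Cl)cc1Cl | intermediate (not isolated)
22 | tert-butyl (2R,3R,4aS,5S,8aR)-5-[(5R)-5-{[tert-butyl(dimethyl)silyl]oxy}octyl]-2-methyl-3-{[(2E,4E)-octa-2,4-dienoyl]oxy}octahydroquinoline-1(2H)-carboxylate | CCC/C=C/C=C/C(=O)O[C@@H]1C[C@H]2[C@@H](CCCC[C@H](O[Si](C)(C)C(C)(C)C)CCC)CCC[C@H]2N(C(=O)OC(C)(C)C)[C@@H]1C | intermediate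
23 | (2R,3R,4aS,5S,8aR)-5-[(5R)-5-hydroxyoctyl]-2-methyldecahydroquinolin-3-yl (2E,4E)-octa-2,4-dienoate | CCC/C=C/C=C/C(=O)O[C@@H]1C[C@H]2[C@@H](CCCC[C@H](O)CCC)CCC[C@H]2N[C@@H]1C | target

**Step count and risks**
Total: 13 steps. Longest linear sequence: 9 steps (steps 1–5, 9, 10, 12, 13).

Step 9 (proposed new method). The tertiary enecarbamate may add too slowly to the iminium ion, so that dienamine self-condensation of 13 takes over. The cascade may also stall after the first bond, or acid may move the double bond of 7 to the exocyclic position and so reverse the order of the two bond formations. Under prolonged acid the C4a centre may epimerise. The fallback uses known reactions and replaces iminium catalysis by a cycloaddition. It sets out from 7 and 13, which are combined in an inverse-electron-demand hetero-Diels–Alder reaction (Eu(fod)3, fod = 6,6,7,7,8,8,8-heptafluoro-2,2-dimethyloctane-3,5-dionate, CH2Cl2, rt), a reaction known for N-vinyl amides and carbamates with α,β-unsaturated aldehydes. The enal should add as a 1-oxadiene to the face of 7 opposite to the axial C2 methyl through the endo transition state and give the cis-fused N,O-ketal F1, in which C4a–C5 is formed and C5 is set relative to C4a by the endo rule instead of by a catalyst. BF3·OEt2 (CH2Cl2, −40 °C → rt) then ionises the N,O-ketal to the N-acyliminium ion, which gives 14 by proton loss. The known acid-promoted addition of a tertiary enamide to an aldehyde closes C7–C8 and dehydration gives 15, where the fallback comes back to the route (reduction in the flask to 16 as in step 9).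

Step 10. The liberated secondary amine may poison the catalyst before the benzyl ether is cleaved, and the hindered 2,6-disubstituted amine may take up the Boc group so slowly that O-acylation competes. The fallback sets out from 16: sodium in liquid ammonia (THF, −78 °C) removes both benzyl groups by electron transfer while the ring alkene and the TBS ether stay, giving amino alcohol F2. Boc2O (CHCl3, 50 °C) gives carbamate F3, and H2, Pd/C, EtOAc then only has to saturate the C7=C8 bond, which rejoins the route at 18.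

Step 12. Acylation of the C3 hydroxyl, flanked by the C2 methyl and the N-Boc group, by the bulky mixed anhydride may be slow, and long exposure of the dienoyl pyridinium ion to 4-(dimethylamino)pyridine may scramble the diene geometry. The fallback sets out from 18: coupling with diethylphosphonoacetic acid (dicyclohexylcarbodiimide, CH2Cl2, rt), a small and reactive acyl donor, gives phosphonoacetate F4. Horner–Wadsworth–Emmons reaction of F4 with (E)-hex-2-enal 19 (LiCl, DBU, MeCN, rt) builds the 2E double bond on the ester and gives 22, where the route is rejoined.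

**Further compounds**
F1 | step 9 | benzyl (4S,4aS,6R,7R,8aR)-6-(benzyloxy)-4-[(5R)-5-{[tert-butyl(dimethyl)silyl]oxy}octyl]-7,8a-dimethyl-4a,5,6,7-tetrahydro-4H-pyrano[2,3-b]pyridine-8(8aH)-carboxylate (endo hetero-Diels–Alder adduct of 7 and 13; ring O bonded to C8a of the quinoline numbering) | O(Cc1ccccc1)[C@@H]1C[C@H]2[C@@H](CCCC[C@H](O[Si](C)(C)C(C)(C)C)CCC)C=CO[C@@]2(C)N(C(=O)OCc3ccccc3)[C@@H]1C
F2 | step 10 | (2R,3R,4aS,5S,8aR)-5-[(5R)-5-{[tert-butyl(dimethyl)silyl]oxy}octyl]-2-methyl-1,2,3,4,4a,5,6,8a-octahydroquinolin-3-ol | O[C@@H]1C[C@H]2[C@@H](CCCC[C@H](O[Si](C)(C)C(C)(C)C)CCC)CC=C[C@H]2N[C@@H]1C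
F3 | step 10 | tert-butyl (2R,3R,4aS,5S,8aR)-5-[(5R)-5-{[tert-butyl(dimethyl)silyl]oxy}octyl]-3-hydroxy-2-methyl-3,4,4a,5,6,8a-hexahydroquinoline-1(2H)-carboxylate | O[C@@H]1C[C@H]2[C@@H](CCCC[C@H](O[Si](C)(C)C(C)(C)C)CCC)CC=C[C@H]2N(C(=O)OC(C)(C)C)[C@@H]1C
F4 | step 12 | tert-butyl (2R,3R,4aS,5S,8aR)-5-[(5R)-5-{[tert-butyl(dimethyl)silyl]oxy}octyl]-3-{[(diethoxyphosphoryl)acetyl]oxy}-2-methyloctahydroquinoline-1(2H)-carboxylate | CCOP(=O)(OCC)CC(=O)O[C@@H]1C[C@H]2[C@@H](CCCC[C@H](O[Si](C)(C)C(C)(C)C)CCC)CCC[C@H]2N(C(=O)OC(C)(C)C)[C@@H]1C
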